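**Assumption:** the target has no stereocentre and no stereogenic double bond, so "single enantiomer" is read as the single achiral compound drawn.

## Retrosynthetic overview

1. The target comes from its bis(methyl ether) by a final O-demethylation.
2. Key disconnection: the aryl–C(=O) bond. The N-tert-butylhydrazone of 4,5-dichloropyrrole-2-carbaldehyde serves as an acyl anion equivalent and is C-arylated by an aryl bromide under palladium catalysis, so two natively electrophilic carbons (aldehyde carbon and C–Br carbon) are joined; the pyrrole N–H and both C–Cl bonds are carried through unprotected.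
3. The aryl bromide comes from 1,3-dimethoxybenzene by C2 lithiation and alkylation with 1-bromo-4-methylpentane, then para-bromination.
4. The hydrazone comes from pyrrole-2-carbaldehyde by 4,5-dichlorination and condensation with tert-butylhydrazine.
5. No ring is built: the benzene ring and the pyrrole ring are both bought intact and are joined last through the carbonyl carbon.

## Route

Step 1
Reactants: 1 1,3-dimethoxybenzene; 2 1-bromo-4-methylpentane
Product: 4 1,3-dimethoxy-2-(4-methylpentyl)benzene, via (2,6-dimethoxyphenyl)lithium 3 (not isolated)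
Conditions: n-BuLi (1.1 equiv), THF, 0 °C to rt, 2 h; then 2 (1.2 equiv), 0 °C to rt, 12 h
Reagents that add atoms: none
Why: Directed ortho-metalation, in which the two methoxy groups together direct n-BuLi to C2, followed by SN2 alkylation of the aryllithium by the unhindered primary bromide.

Step 2
Reactants: 4 1,3-dimethoxy-2-(4-methylpentyl)benzene
Product: 5 1-bromo-2,4-dimethoxy-3-(4-methylpentyl)benzene
Conditions: NBS (1.05 equiv), MeCN, 0 °C to rt
Reagents that add atoms: N-bromosuccinimide, O=C1CCC(=O)N1Br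
Why: Electrophilic aromatic bromination, which goes to the only free position that is para to one methoxy group and ortho to the other (C5 is meta to both), and the mild reagent stops at the monobromide.

Step 3
Reactants: 6 1H-pyrrole-2-carbaldehyde
Product: 9 4,5-dichloro-1H-pyrrole-2-carbaldehyde, via 4-chloro-1H-pyrrole-2-carbaldehyde 7 (not isolated), via 5-chloro-1H-pyrrole-2-carbaldehyde 8 (not isolated)
Conditions: SO2Cl2 (2.05 equiv), Et2O, 0 °C to rt; recrystallise
Reagents that add atoms: sulfuryl chloride, O=S(=O)(Cl)Cl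
Why: Electrophilic aromatic chlorination of a 2-acylpyrrole, in which the formyl group leaves C4 and C5 as the reactive positions, so both monochloro isomers converge on the 4,5-dichloride while the deactivated C3 stays free.

Step 4
Reactants: 9 4,5-dichloro-1H-pyrrole-2-carbaldehyde
Product: 10 2-[(E)-(2-tert-butylhydrazinylidene)methyl]-4,5-dichloro-1H-pyrrole
Conditions: t-BuNHNH2·HCl (1.1 equiv), NaOAc (1.2 equiv), EtOH, rt; use promptly under N2
Reagents that add atoms: tert-butylhydrazine hydrochloride, CC(C)(C)NN.Cl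
Why: Hydrazone condensation, in which only the unhindered NH2 terminus of the hydrazine can condense and the E-hydrazone forms as the thermodynamic isomer.

Step 5
Reactants: 5 1-bromo-2,4-dimethoxy-3-(4-methylpentyl)benzene; 10 2-[(E)-(2-tert-butylhydrazinylidene)methyl]-4,5-dichloro-1H-pyrrole
Product: 13 (4,5-dichloro-1H-pyrrol-2-yl)[2,4-dimethoxy-3-(4-methylpentyl)phenyl]methanone, via tert-butyl azo compound 11 (not isolated), via ketone tert-butylhydrazone 12 (not isolated)
Conditions: Pd2(dba)3 (2.5 mol %), DPEphos (6 mol %), NaOtBu (2.5 equiv), 1,4-dioxane, 90 °C; then 3 M aq. HCl, THF, 50 °C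
Reagents that add atoms: water, O
Why: Palladium-catalysed C-arylation of an N-tert-butylhydrazone used as an acyl anion equivalent: 5 adds oxidatively to zerovalent palladium, the deprotonated hydrazone (a diaza-allyl anion) reductively eliminates at carbon because the tert-butyl group blocks its nitrogen, and the racemic azo compound tautomerises to the ketone hydrazone that aqueous acid hydrolyses. The 2,5-flanked, electron-poor dichloropyrrolide (formed by the extra equivalent of base) is too hindered to N-arylate with an ortho-substituted aryl group, and the pyrrole C–Cl bonds are inert to this catalyst.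

Step 6
Reactants: 13 (4,5-dichloro-1H-pyrrol-2-yl)[2,4-dimethoxy-3-(4-methylpentyl)phenyl]methanone
Product: 15 (4,5-dichloro-1H-pyrrol-2-yl)[2,4-dihydroxy-3-(4-methylpentyl)phenyl]methanone, via bis(dibromoboryl) ether 14 (not isolated)
Conditions: BBr3 (5 equiv), CH2Cl2, −78 °C to rt; then H2O
Reagents that add atoms: none
Why: Lewis-acid O-demethylation of aryl methyl ethers with BBr3, in which the ortho ether is activated by chelation to the ketone, excess reagent cleaves the para ether, and the acyl-deactivated dichloropyrrole tolerates the reagent.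

## Compound list

1 | 1,3-dimethoxybenzene | COc1cccc(OC)c1 | starting material
2 | 1-bromo-4-methylpentane | CC(C)CCCBr | starting material
3 | (2,6-dimethoxyphenyl)lithium | [Li]c1c(OC)cccc1OC | intermediate
4 | 1,3-dimethoxy-2-(4-methylpentyl)benzene | CC(C)CCCc1c(OC)cccc1OC | intermediate
5 | 1-bromo-2,4-dimethoxy-3-(4-methylpentyl)benzene | CC(C)CCCc1c(OC)ccc(Br)c1OC | intermediate
6 | 1H-pyrrole-2-carbaldehyde | O=Cc1ccc[nH]1 | starting material
7 | 4-chloro-1H-pyrrole-2-carbaldehyde | O=Cc1cc(Cl)c[nH]1 | intermediate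
8 | 5-chloro-1H-pyrrole-2-carbaldehyde | O=Cc1ccc(Cl)[nH]1 | intermediate
9 | 4,5-dichloro-1H-pyrrole-2-carbaldehyde | O=Cc1cc(Cl)c(Cl)[nH]1 | intermediate
10 | 2-[(E)-(2-tert-butylhydrazinylidene)methyl]-4,5-dichloro-1H-pyrrole | CC(C)(C)N/N=C/c1cc(Cl)c(Cl)[nH]1 | intermediate
11 | (E)-1-tert-butyl-2-{(4,5-dichloro-1H-pyrrol-2-yl)[2,4-dimethoxy-3-(4-methylpentyl)phenyl]methyl}diazene (racemic at CH, erased in the same step) | CC(C)CCCc1c(OC)ccc(C(/N=N/C(C)(C)C)c2cc(Cl)c(Cl)[nH]2)c1OC | intermediate
12 | N-tert-butylhydrazone of ketone 13 (E/Z mixture) | CC(C)CCCc1c(OC)ccc(C(=NNC(C)(C)C)c2cc(Cl)c(Cl)[nH]2)c1OC | intermediate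
13 | (4,5-dichloro-1H-pyrrol-2-yl)[2,4-dimethoxy-3-(4-methylpentyl)phenyl]methanone | CC(C)CCCc1c(OC)ccc(C(=O)c2cc(Cl)c(Cl)[nH]2)c1OC | intermediate
14 | bis(dibromoboryl) ether of 15 (simplest formulation) | CC(C)CCCc1c(OB(Br)Br)ccc(C(=O)c2cc(Cl)c(Cl)[nH]2)c1OB(Br)Br | intermediate
15 | (4,5-dichloro-1H-pyrrol-2-yl)[2,4-dihydroxy-3-(4-methylpentyl)phenyl]methanone | CC(C)CCCc1c(O)ccc(C(=O)c2cc(Cl)c(Cl)[nH]2)c1O | target

## Summary and risks

Total step count: 6. Longest linear sequence: 4 steps (1 → 4 → 5 → 13 → 15, or 6 → 9 → 10 → 13 → 15).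

**Most likely to fail, first: step 5.** The doubly deprotonated pyrrole hydrazone may bind palladium through nitrogen, and the bromide is electron-rich and ortho-substituted. The fallback blocks the pyrrole nitrogen so that the nucleophile is a simple monoanion; it sets out from 9 and comes back at 13. Aldehyde 9 is N-alkylated (NaH, 2-(trimethylsilyl)ethoxymethyl chloride, DMF, 0 °C) to 4,5-dichloro-1-{[2-(trimethylsilyl)ethoxy]methyl}-1H-pyrrole-2-carbaldehyde F1. Condensation with tert-butylhydrazine hydrochloride and NaOAc gives its (E)-N-tert-butylhydrazone F2. Coupling with 5 (Pd2(dba)3, DPEphos, NaOtBu 1.3 equiv, dioxane, 90 °C) gives the N-protected azo compound F3, which tautomerises to the N-protected ketone tert-butylhydrazone F4. Aqueous oxalic acid in THF hydrolyses it to the N-protected ketone F5, and n-Bu4NF with ethylenediamine in THF at 60 °C removes the nitrogen protecting group to give 13.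

**Second: step 3.** Dichlorination of the free aldehyde may give isomer mixtures or a trichloride. The fallback moves the chlorination to after the coupling; it sets out from 6 and comes back at 13. Aldehyde 6 is condensed with tert-butylhydrazine hydrochloride and NaOAc to 2-[(E)-(2-tert-butylhydrazinylidene)methyl]-1H-pyrrole F6. Coupling with 5 under the step 5 conditions passes through the chlorine-free azo compound F7 and the chlorine-free ketone tert-butylhydrazone F8, and acid hydrolysis gives [2,4-dimethoxy-3-(4-methylpentyl)phenyl](1H-pyrrol-2-yl)methanone F9. SO2Cl2 (2.05 equiv, CH2Cl2, 0 °C) then chlorinates the 2-aroylpyrrole, the most nucleophilic ring, through the 4-chloropyrrolyl ketone F10 and the 5-chloropyrrolyl ketone F11 to 13.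

**Third: step 6.** The non-chelated para ether may cleave slowly and the halopyrrole ketone may suffer under BBr3. The fallback swaps the methyl ethers for acetals that fall off in the hydrazone hydrolysis; it sets out from 4 and comes back at 15. Arene 4 is demethylated at the robust stage (48 % aq. HBr, AcOH, reflux) to 2-(4-methylpentyl)benzene-1,3-diol F12. Chloromethyl methyl ether and i-Pr2NEt in CH2Cl2 give 1,3-bis(methoxymethoxy)-2-(4-methylpentyl)benzene F13, and NBS in MeCN gives 1-bromo-2,4-bis(methoxymethoxy)-3-(4-methylpentyl)benzene F14. Coupling with 10 under the step 5 conditions gives the bis(methoxymethyl) azo compound F15, which tautomerises to the bis(methoxymethyl) ketone tert-butylhydrazone F16. Aqueous HCl (3 M) in THF at 50 °C then hydrolyses the hydrazone and both acetals in one operation to 15.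

## Further compounds

F1 | step 5 | 4,5-dichloro-1-{[2-(trimethylsilyl)ethoxy]methyl}-1H-pyrrole-2-carbaldehyde | O=Cc1cc(Cl)c(Cl)n1COCC[Si](C)(C)C
F2 | step 5 | (E)-N-tert-butylhydrazone of F1 | CC(C)(C)N/N=C/c1cc(Cl)c(Cl)n1COCC[Si](C)(C)C
F3 | step 5 | N-protected azo compound (racemic at CH, E azo) | CC(C)CCCc1c(OC)ccc(C(/N=N/C(C)(C)C)c2cc(Cl)c(Cl)n2COCC[Si](C)(C)C)c1OC
F4 | step 5 | N-protected ketone tert-butylhydrazone (E/Z mixture) | CC(C)CCCc1c(OC)ccc(C(=NNC(C)(C)C)c2cc(Cl)c(Cl)n2COCC[Si](C)(C)C)c1OC
F5 | step 5 | (4,5-dichloro-1-{[2-(trimethylsilyl)ethoxy]methyl}-1H-pyrrol-2-yl)[2,4-dimethoxy-3-(4-methylpentyl)phenyl]methanone | CC(C)CCCc1c(OC)ccc(C(=O)c2cc(Cl)c(Cl)n2COCC[Si](C)(C)C)c1OC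
F6 | step 3 | 2-[(E)-(2-tert-butylhydrazinylidene)methyl]-1H-pyrrole | CC(C)(C)N/N=C/c1ccc[nH]1
F7 | step 3 | chlorine-free azo compound (racemic at CH, E azo) | CC(C)CCCc1c(OC)ccc(C(/N=N/C(C)(C)C)c2ccc[nH]2)c1OC
F8 | step 3 | chlorine-free ketone tert-butylhydrazone (E/Z mixture) | CC(C)CCCc1c(OC)ccc(C(=NNC(C)(C)C)c2ccc[nH]2)c1OC
F9 | step 3 | [2,4-dimethoxy-3-(4-methylpentyl)phenyl](1H-pyrrol-2-yl)methanone | CC(C)CCCc1c(OC)ccc(C(=O)c2ccc[nH]2)c1OC
F10 | step 3 | (4-chloro-1H-pyrrol-2-yl)[2,4-dimethoxy-3-(4-methylpentyl)phenyl]methanone | CC(C)CCCc1c(OC)ccc(C(=O)c2cc(Cl)c[nH]2)c1OC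
F11 | step 3 | (5-chloro-1H-pyrrol-2-yl)[2,4-dimethoxy-3-(4-methylpentyl)phenyl]methanone | CC(C)CCCc1c(OC)ccc(C(=O)c2ccc(Cl)[nH]2)c1OC
F12 | step 6 | 2-(4-methylpentyl)benzene-1,3-diol | CC(C)CCCc1c(O)cccc1O
F13 | step 6 | 1,3-bis(methoxymethoxy)-2-(4-methylpentyl)benzene | CC(C)CCCc1c(OCOC)cccc1OCOC
F14 | step 6 | 1-bromo-2,4-bis(methoxymethoxy)-3-(4-methylpentyl)benzene | CC(C)CCCc1c(OCOC)ccc(Br)c1OCOC
F15 | step 6 | bis(methoxymethyl) azo compound (racemic at CH, E azo) | CC(C)CCCc1c(OCOC)ccc(C(/N=N/C(C)(C)C)c2cc(Cl)c(Cl)[nH]2)c1OCOC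
F16 | step 6 | bis(methoxymethyl) ketone tert-butylhydrazone (E/Z mixture) | CC(C)CCCc1c(OCOC)ccc(C(=NNC(C)(C)C)c2cc(Cl)c(Cl)[nH]2)c1OCOC
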